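**Plan**
- Retrosynthesis: in each quinone ring the two bonds joining the MeO–C=C–Me edge to the two carbonyl carbons are cut, in both rings at once. This leaves 1-methoxyprop-1-yne and the four-carbon arc O=C–C(O)=C(CH2)–C=O, stored as a cyclobut-2-en-1-one. The two ring–CH2 bonds of the C14 tether are cut next.
- Enabling feature: in that cyclobutenone the strained C1(=O)–C4 σ bond is allylic to C2=C3 and C4 carries an oxygen donor, so the four-membered ring opens to a vinylketene whose C1=C2 bond takes up the polarised C≡C of the ynol ether. C1=O and C2–O become the para quinone oxygens and C4–O becomes the hydroxyl.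
- Forward: diisopropyl squarate is reduced and MOM-protected; a C14 bis-Grignard reagent joins two such rings (addition, then Stork–Danheiser transposition); both benzene rings then arise together in a two-fold Danheiser benzannulation; oxidative dealkylation gives the bis-quinone and MOM cleavage the target.
- Stereochemistry: the target has no stereocentre; the sp3 centres of the intermediates form unselectively and vanish on aromatisation.

Key step: step 5

Remark: the tether is read as tetradecane-1,14-diyl (fourteen CH2 groups); intermediates with sp3 ring carbons are stereoisomer mixtures and are written without configuration; a two-fold step consumes two molecules of the partner compound, and the second molecule is entered under "Reagents that add atoms".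

**Step 1**
Reactants: 1 diisopropyl squarate (3,4-diisopropoxycyclobut-3-ene-1,2-dione)
Product: 2 4-hydroxy-2,3-diisopropoxycyclobut-2-en-1-one (racemic)
Conditions: LiAlH(OtBu)3 (1.1 equiv), THF, −78 → 0 °C; aq. potassium sodium tartrate (KNaC4H4O6) work-up
Reagents that add atoms: none
Why: 1,2-reduction of one vinylogous-ester carbonyl of a squarate by the mild, hindered hydride LiAlH(OtBu)3 should stop at the 4-hydroxycyclobutenone, the new carbinol centre forming as a racemate of no consequence.

**Step 2**
Reactants: 2 4-hydroxy-2,3-diisopropoxycyclobut-2-en-1-one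
Product: 3 2,3-diisopropoxy-4-(methoxymethoxy)cyclobut-2-en-1-one (racemic)
Conditions: MOMCl, iPr2NEt, CH2Cl2, 0 °C → rt
Reagents that add atoms: chloromethyl methyl ether (MOMCl), COCCl
Why: O-alkylation of the secondary alcohol under amine base (acetal-type protection) avoids the alkoxide that would trigger ring opening and installs a non-migrating oxygen substituent for the later electrocyclic opening.

**Step 3**
Reactants: 3 2,3-diisopropoxy-4-(methoxymethoxy)cyclobut-2-en-1-one (2 equiv); 4 1,14-dibromotetradecane
Product: 7 3,3'-(tetradecane-1,14-diyl)bis[2-isopropoxy-4-(methoxymethoxy)cyclobut-2-en-1-one], via bis-Grignard reagent 5 (not isolated), via bis-carbinol 6 (not isolated)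
Conditions: 4, Mg, I2 (cat.), THF, 40 °C; 3 (2 equiv), THF, −78 → 0 °C; then 1 M aq. HCl, 0 °C
Reagents that add atoms: cyclobutenone 3 (second molecule), CC(C)OC1=C(OC(C)C)C(OCOC)C1=O; water, O
Why: each C–MgBr end of the bis-Grignard reagent adds 1,2 to the carbonyl of one molecule of 3 (two molecules of 3 per tether), then acid-induced ionisation of the tertiary allylic carbinols and hydrolysis of the isopropoxy-stabilised cations (Stork–Danheiser transposition) should move each carbonyl to the former C3 and place the tether on the β-carbon, the MOM-bearing centres forming unselectively.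

**Step 4**
Reactants: 8 chloroacetaldehyde dimethyl acetal (2-chloro-1,1-dimethoxyethane)
Product: 10 1-methoxyprop-1-yne, via sodium methoxyacetylide 9 (not isolated)
Conditions: NaNH2 (3.1 equiv), liq. NH3, −33 °C; then MeI, −33 °C; NH3 evaporated, aqueous work-up, distillation
Reagents that add atoms: iodomethane, CI
Why: double elimination (MeOH, then HCl) from the chloroacetal by NaNH2 gives the acetylide of methoxyethyne, and its C-alkylation with MeI in liquid ammonia (acetylide alkylation) should give the ynol ether.

**Step 5**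
Reactants: 7 3,3'-(tetradecane-1,14-diyl)bis[2-isopropoxy-4-(methoxymethoxy)cyclobut-2-en-1-one]; 10 1-methoxyprop-1-yne
Product: 15 3,3'-(tetradecane-1,14-diyl)bis[4-isopropoxy-5-methoxy-2-(methoxymethoxy)-6-methylphenol], via bis-vinylketene 11 (not isolated), via bis-alkenylcyclobutenone 12 (not isolated), via bis-dienylketene 13 (not isolated), via bis-cyclohexadienone 14 (not isolated)
Conditions: 10 (6 equiv), toluene (0.05 M), sealed tube, 80 °C then 110 °C
Reagents that add atoms: 1-methoxyprop-1-yne 10 (second molecule), CC#COC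
Why: Heating opens each cyclobutenone by 4π conrotatory cleavage of the C1–C4 bond, the C4 methoxymethoxy group rotating outward, to an (isopropoxy)vinylketene; its C1=C2 bond then adds the ynol ether in a [2+2] cycloaddition in which the nucleophilic methyl-bearing alkyne carbon bonds to the ketene carbonyl carbon and the methoxy-bearing carbon to C2, so both new ring bonds are made in this one event. The resulting 4-alkenyl-4-isopropoxycyclobutenone opens again (4π, isopropoxy outward, alkenyl inward) to a dienylketene, which closes the six-membered ring by 6π disrotatory electrocyclisation of the ketene carbon onto the MOM-oxygenated terminus and tautomerises to the phenol. This is the Danheiser benzannulation of a cyclobutenone with an alkoxyalkyne, run here at both ends of the tether at once, one molecule of 10 being taken up per ring. No stereocentre remains, since the sp3 centres of 7, 12 and 14 are erased on aromatisation. The regiochemistry needed (methyl next to the phenol carbon, methoxy next to the isopropoxy-bearing carbon) is secured by the polarisation of the ynol ether against the electrophilic ketene carbon; capture ahead of ketene self-reaction is secured by excess ynol ether, moderate dilution and a methoxy alkyne that cannot lose an alkene by retro-ene fragmentation.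

**Step 6**
Reactants: 15 3,3'-(tetradecane-1,14-diyl)bis[4-isopropoxy-5-methoxy-2-(methoxymethoxy)-6-methylphenol]
Product: 16 3,3'-(tetradecane-1,14-diyl)bis[5-methoxy-2-(methoxymethoxy)-6-methylcyclohexa-2,5-diene-1,4-dione]
Conditions: PhI(OAc)2 (2.2 equiv), MeCN–H2O, 0 °C
Reagents that add atoms: water, O
Why: oxidative dealkylation of a para-alkoxyphenol by a trivalent-iodine reagent (ligand exchange at the only free phenol, attack of water at the para carbon bearing isopropoxy, collapse of the hemiketal) should give the para-quinone and leave the MOM-protected ortho oxygen untouched.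

**Step 7**
Reactants: 16 3,3'-(tetradecane-1,14-diyl)bis[5-methoxy-2-(methoxymethoxy)-6-methylcyclohexa-2,5-diene-1,4-dione]
Product: 17 3,3'-(tetradecane-1,14-diyl)bis(2-hydroxy-5-methoxy-6-methylcyclohexa-2,5-diene-1,4-dione) (CNP0278640.0)
Conditions: CF3CO2H, CH2Cl2, 0 °C → rt; aqueous work-up
Reagents that add atoms: none
Why: acid-catalysed cleavage of the MOM acetal through the methoxymethyl cation is far faster for this vinylogous MOM ester than any cleavage of the methyl vinylogous ester and should unmask the 2-hydroxyquinone.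

**Compound list**
1 | diisopropyl squarate (3,4-diisopropoxycyclobut-3-ene-1,2-dione) | CC(C)OC1=C(OC(C)C)C(=O)C1=O | starting material
2 | 4-hydroxy-2,3-diisopropoxycyclobut-2-en-1-one (racemic) | CC(C)OC1=C(OC(C)C)C(O)C1=O | intermediate
3 | 2,3-diisopropoxy-4-(methoxymethoxy)cyclobut-2-en-1-one (racemic) | CC(C)OC1=C(OC(C)C)C(OCOC)C1=O | intermediate
4 | 1,14-dibromotetradecane | BrCCCCCCCCCCCCCCBr | starting material
5 | tetradecane-1,14-diylbis(magnesium bromide) | Br[Mg]CCCCCCCCCCCCCC[Mg]Br | intermediate
6 | 1,1'-(tetradecane-1,14-diyl)bis[2,3-diisopropoxy-4-(methoxymethoxy)cyclobut-2-en-1-ol] (stereoisomer mixture) | COCOC1C(OC(C)C)=C(OC(C)C)C1(O)CCCCCCCCCCCCCCC1(O)C(OC(C)C)=C(OC(C)C)C1OCOC | intermediate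
7 | 3,3'-(tetradecane-1,14-diyl)bis[2-isopropoxy-4-(methoxymethoxy)cyclobut-2-en-1-one] (rac/meso mixture) | COCOC1C(=O)C(OC(C)C)=C1CCCCCCCCCCCCCCC1=C(OC(C)C)C(=O)C1OCOC | intermediate
8 | chloroacetaldehyde dimethyl acetal (2-chloro-1,1-dimethoxyethane) | COC(CCl)OC | starting material
9 | sodium methoxyacetylide | [Na+].[C-]#COC | intermediate
10 | 1-methoxyprop-1-yne | CC#COC | intermediate
11 | bis-vinylketene: 3,3'-(tetradecane-1,14-diyl)bis[2-isopropoxy-4-(methoxymethoxy)buta-1,3-dien-1-one], both enol-ether double bonds E | O=C=C(OC(C)C)/C(=C/OCOC)CCCCCCCCCCCCCC/C(=C\OCOC)C(OC(C)C)=C=O | intermediate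
12 | bis-alkenylcyclobutenone: 4,4'-[(1E,17E)-1,18-bis(methoxymethoxy)octadeca-1,17-diene-2,17-diyl]bis(4-isopropoxy-3-methoxy-2-methylcyclobut-2-en-1-one) (ring C4 unselective) | O=C1C(C)=C(OC)C1(OC(C)C)/C(=C/OCOC)CCCCCCCCCCCCCC/C(=C\OCOC)C1(OC(C)C)C(OC)=C(C)C1=O | intermediate
13 | bis-dienylketene: 5,5'-(tetradecane-1,14-diyl)bis[4-isopropoxy-3-methoxy-6-(methoxymethoxy)-2-methylhexa-1,3,5-trien-1-one], 3Z,5E at each end | O=C=C(C)/C(OC)=C(OC(C)C)\C(=C\OCOC)CCCCCCCCCCCCCC/C(=C\OCOC)/C(OC(C)C)=C(OC)\C(C)=C=O | intermediate
14 | bis-cyclohexadienone: 3,3'-(tetradecane-1,14-diyl)bis[4-isopropoxy-5-methoxy-2-(methoxymethoxy)-6-methylcyclohexa-3,5-dien-1-one] (stereoisomer mixture) | COCOC1C(=O)C(C)=C(OC)C(OC(C)C)=C1CCCCCCCCCCCCCCC1=C(OC(C)C)C(OC)=C(C)C(=O)C1OCOC | intermediate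
15 | 3,3'-(tetradecane-1,14-diyl)bis[4-isopropoxy-5-methoxy-2-(methoxymethoxy)-6-methylphenol] | COCOc1c(O)c(C)c(OC)c(OC(C)C)c1CCCCCCCCCCCCCCc1c(OC(C)C)c(OC)c(C)c(O)c1OCOC | intermediate
16 | 3,3'-(tetradecane-1,14-diyl)bis[5-methoxy-2-(methoxymethoxy)-6-methylcyclohexa-2,5-diene-1,4-dione] | COC1=C(C)C(=O)C(OCOC)=C(CCCCCCCCCCCCCCC2=C(OCOC)C(=O)C(C)=C(OC)C2=O)C1=O | intermediate
17 | 3,3'-(tetradecane-1,14-diyl)bis(2-hydroxy-5-methoxy-6-methylcyclohexa-2,5-diene-1,4-dione) | COC1=C(C)C(=O)C(O)=C(CCCCCCCCCCCCCCC2=C(O)C(=O)C(C)=C(OC)C2=O)C1=O | target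

**Totals**
Total step count: 7. Longest linear sequence: 6 steps (1 → 2 → 3 → 7 → 15 → 16 → 17); step 4 is a side branch.

**Steps most likely to fail**

1. Step 5. Capture of the transient vinylketene by the ynol ether is bimolecular and may lose to re-closure, ketene dimerisation, acylation of the phenol already formed or loss of propene from the isopropoxyketene; the second annulation may also stall after the first.
Fallback (ring built by a Moore rearrangement instead of a ketene–alkyne cycloaddition; sets out from 5 and 1, comes back at 17): the bis-Grignard reagent 5 is added to diisopropyl squarate 1 (2 equiv, THF, −78 °C) and the adduct is treated with catalytic HCl to give 4,4'-(tetradecane-1,14-diyl)bis(3-isopropoxycyclobut-3-ene-1,2-dione) F1. (Z)-2-Bromo-1-methoxyprop-1-ene F2 is made from commercial 2-bromo-1,1-dimethoxypropane with Me3SiOTf/iPr2NEt. Bromine–lithium exchange with t-BuLi (Et2O, −78 °C) gives (1-methoxyprop-1-en-2-yl)lithium F3, with lithium cis to methoxy. It adds to the more electrophilic carbonyl of each ring of F1, the one next to the isopropoxy-bearing carbon, to give the bis(4-alkenyl-4-hydroxycyclobutenone) F4. Heating F4 in toluene at 110 °C (ring opening to the dienylketene, 6π closure, tautomerisation) should give the bis-hydroquinone F5. Ag2O should oxidise it to the bis-quinone isopropyl ether F6, and BCl3 (CH2Cl2, −78 °C) should remove the isopropyl groups in preference to methyl to give 17.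

2. Step 3. The two-fold addition may stop at the mono-adduct (Wurtz coupling while the bis-Grignard reagent forms, poor solubility of the bis-organometallic), or the acid-induced transposition may be accompanied by loss of the MOM group.
Fallback (tether closed by olefin metathesis instead of a bis-nucleophile; sets out from 3, comes back at 7): oct-7-en-1-ylmagnesium bromide F7 (from commercial 8-bromooct-1-ene and Mg) is added to 3 and the adduct is transposed with dilute HCl to 2-isopropoxy-4-(methoxymethoxy)-3-(oct-7-en-1-yl)cyclobut-2-en-1-one F8. Self-metathesis of F8 with the second-generation Grubbs catalyst RuCl2(=CHPh)(PCy3)(H2IMes) (CH2Cl2, 40 °C, ethene removed) should give the tetradec-7-ene-1,14-diyl-linked bis-cyclobutenone F9 as an E/Z mixture. Diimide (2-nitrobenzenesulfonyl hydrazide, Et3N) should reduce the disubstituted alkene only and give 7.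

3. Step 6. Water may attack the phenoxenium intermediate at the ortho carbon carrying the MOM ether instead of the para carbon, or the electron-rich ring may be over-oxidised with partial loss of MOM, giving mixtures.
Fallback (deprotection first, oxidation last; sets out from 15, comes back at 17): BCl3 (CH2Cl2, −78 → −20 °C) should cleave the isopropyl and MOM ethers of 15 but not the methyl ether, giving the bis(benzene-1,2,4-triol) F10. Air (or Ag2O, Et2O) should oxidise each triol ring to the 2-hydroxy-1,4-benzoquinone; the hydroxy-para-quinone and its ortho-quinone tautomer are the same compound, so either mode of oxidation leads to 17.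

**Further compounds**
F1 | step 5 | 4,4'-(tetradecane-1,14-diyl)bis(3-isopropoxycyclobut-3-ene-1,2-dione) | CC(C)OC1=C(CCCCCCCCCCCCCCC2=C(OC(C)C)C(=O)C2=O)C(=O)C1=O
F2 | step 5 | (Z)-2-bromo-1-methoxyprop-1-ene | Br/C(C)=C\OC
F3 | step 5 | (1-methoxyprop-1-en-2-yl)lithium, lithium cis to methoxy | [Li]/C(C)=C\OC
F4 | step 5 | 2,2'-(tetradecane-1,14-diyl)bis[4-hydroxy-3-isopropoxy-4-(1-methoxyprop-1-en-2-yl)cyclobut-2-en-1-one] | CO\C=C(C)/C1(O)C(OC(C)C)=C(CCCCCCCCCCCCCCC2=C(OC(C)C)C(O)(/C(C)=C\OC)C2=O)C1=O
F5 | step 5 | 2,2'-(tetradecane-1,14-diyl)bis(3-isopropoxy-6-methoxy-5-methylbenzene-1,4-diol) | COc1c(C)c(O)c(OC(C)C)c(CCCCCCCCCCCCCCc2c(O)c(OC)c(C)c(O)c2OC(C)C)c1O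
F6 | step 5 | 3,3'-(tetradecane-1,14-diyl)bis(2-isopropoxy-5-methoxy-6-methylcyclohexa-2,5-diene-1,4-dione) | COC1=C(C)C(=O)C(OC(C)C)=C(CCCCCCCCCCCCCCC2=C(OC(C)C)C(=O)C(C)=C(OC)C2=O)C1=O
F7 | step 3 | oct-7-en-1-ylmagnesium bromide | C=CCCCCCC[Mg]Br
F8 | step 3 | 2-isopropoxy-4-(methoxymethoxy)-3-(oct-7-en-1-yl)cyclobut-2-en-1-one | C=CCCCCCCC1=C(OC(C)C)C(=O)C1OCOC
F9 | step 3 | 3,3'-(tetradec-7-ene-1,14-diyl)bis[2-isopropoxy-4-(methoxymethoxy)cyclobut-2-en-1-one] (E/Z mixture) | COCOC1C(=O)C(OC(C)C)=C1CCCCCCC=CCCCCCCC1=C(OC(C)C)C(=O)C1OCOC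
F10 | step 6 | 3,3'-(tetradecane-1,14-diyl)bis(5-methoxy-6-methylbenzene-1,2,4-triol) | COc1c(C)c(O)c(O)c(CCCCCCCCCCCCCCc2c(O)c(O)c(C)c(OC)c2O)c1O
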